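The route builds the arene last. The feature exploited is the 1,3,5 pattern of the benzene ring (C1 side chain, C3 OMe, C5 OH): it is the dehydrogenated form of a 5-alkyl-3-methoxycyclohex-2-enone, itself the mono-enol ether of a symmetric 5-alkylcyclohexane-1,3-dione. One Michael–Claisen operation between dimethyl malonate and a methyl enone forms ring bonds C1–C2 and C3–C4 and closes the six-membered carbocycle with oxygen already on C3 and C5. The precursor is (R,E)-17-(benzyloxy)-6-(tert-butyldimethylsilyloxy)heptadec-3-en-2-one; its single stereocentre, the future acetoxy carbon C2′, comes from a Brown allylboration of an aldehyde made from dodecane-1,12-diol.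

Key step: step 6

Remark on the chemistry: the acetoxy carbon of the target is read as R (OAc > ArCH2 > alkyl chain > H); O-methylation of the symmetric dione 14 turns ring carbon C5 into a stereocentre, so 15, 16 and 17 are pairs of epimers at that carbon and not single isomers, and both epimers give the same arene in step 9.

Step 1
Reactants: 1 dodecane-1,12-diol
Product: 2 12-(benzyloxy)dodecan-1-ol
Conditions: NaH (1.0 equiv), BnBr (1.0 equiv), Bu4NI (cat.), THF/DMF, 0 °C → rt; 1 in 2.5-fold excess, recovered
Reagents that add atoms: benzyl bromide, BrCc1ccccc1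
Why: Williamson etherification with one equivalent of alkoxide in an excess of the cheap diol should give mainly the monoether, and the unreacted diol is easily separated and reused.

Step 2
Reactants: 2 12-(benzyloxy)dodecan-1-ol
Product: 3 12-(benzyloxy)dodecanal
Conditions: PhI(OAc)2 (1.1 equiv), TEMPO (10 mol%), CH2Cl2, rt
Reagents that add atoms: none
Why: TEMPO-catalysed oxidation with PhI(OAc)2 as terminal oxidant stops at the aldehyde and leaves the benzyl ether untouched.

Step 3
Reactants: 3 12-(benzyloxy)dodecanal; 4 B-allyldiisopinocampheylborane of the (+)-α-pinene series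
Product: 6 (R)-15-(benzyloxy)pentadec-1-en-4-ol, via borinate ester 5 (not isolated)
Conditions: 4 (1.3 equiv, 1 M in pentane), Et2O, −78 °C; then 3 M NaOH, 30% H2O2, 0 °C → rt
Reagents that add atoms: 4 B-allyldiisopinocampheylborane, C=CCB([C@@H]1C[C@@H]2C[C@@H](C2(C)C)[C@H]1C)[C@@H]1C[C@@H]2C[C@@H](C2(C)C)[C@H]1C
Why: Brown asymmetric allylboration through a closed chair transition state, in which the isopinocampheyl groups derived from (+)-α-pinene direct the allyl group to the Si face of an unbranched aliphatic aldehyde and so set the (R) carbinol centre under reagent control, followed by oxidative cleavage of the borinate.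

Step 4
Reactants: 6 (R)-15-(benzyloxy)pentadec-1-en-4-ol
Product: 7 (R)-tert-butyl{[15-(benzyloxy)pentadec-1-en-4-yl]oxy}dimethylsilane
Conditions: TBSCl (1.3 equiv), imidazole (2.5 equiv), DMF, rt
Reagents that add atoms: tert-butyldimethylsilyl chloride, CC(C)(C)[Si](C)(C)Cl
Why: Imidazole-promoted silylation of a secondary alcohol is routine, and the resulting alkyl silyl ether tolerates metathesis, alkoxide, hydroxide and LiN(iPr)2 in the later steps.

Step 5
Reactants: 7 (R)-tert-butyl{[15-(benzyloxy)pentadec-1-en-4-yl]oxy}dimethylsilane; 8 methyl vinyl ketone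
Product: 9 (R,E)-17-(benzyloxy)-6-(tert-butyldimethylsilyloxy)heptadec-3-en-2-one
Conditions: 8 (4 equiv), second-generation Grubbs catalyst RuCl2(=CHPh)(PCy3)(H2IMes) (3 mol%), CH2Cl2, 40 °C
Reagents that add atoms: 8 methyl vinyl ketone, C=CC(C)=O
Why: Olefin cross-metathesis of a terminal alkene with an excess of the electron-poor partner methyl vinyl ketone should give the cross product as the E-enone, driven by loss of ethene.

Step 6
Reactants: 9 (R,E)-17-(benzyloxy)-6-(tert-butyldimethylsilyloxy)heptadec-3-en-2-one; 10 dimethyl malonate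
Product: 12 methyl 6-[(R)-13-(benzyloxy)-2-(tert-butyldimethylsilyloxy)tridecyl]-2,4-dioxocyclohexane-1-carboxylate, via Michael adduct 11 (not isolated)
Conditions: 10 (1.5 equiv), NaOMe (1.3 equiv), MeOH, 0 °C → rt; then reflux; then 1 M HCl, 0 °C, to pH 3
Reagents that add atoms: 10 dimethyl malonate, COC(=O)CC(=O)OC
Why: Pre-formed sodium dimethyl malonate adds to the β-carbon (C4) of enone 9 in a Michael reaction (ring bond C1–C2), and on heating the methyl-side ketone enolate of adduct 11 attacks one malonate ester carbonyl and expels methoxide (ring bond C3–C4), the product being trapped as its stabilised β-dicarbonyl enolate, which pulls both equilibria forward. The closest known reaction type is the Michael–Claisen annulation of alk-3-en-2-ones with malonic esters, the standard entry to 5-alkylcyclohexane-1,3-diones. The carbocycle closes in a 6-(enolendo)-exo-trig acyl substitution, a mode favoured by Baldwin's rules for enolates. The two ring stereocentres formed (the carbons bearing the ester and the side chain) are left uncontrolled because both become sp2 centres on decarboxylation and aromatization, and the (R)-silyloxy carbon takes part in no bond change. The selectivity needed is conjugate addition ahead of γ-deprotonation and vinylogous E1cB loss of the δ-silyloxy group; it is secured by the soft, weakly basic malonate anion used with a small excess of malonate so that little free methoxide meets the enone at 0 °C, by the modest leaving-group ability of a silanolate, and by heating only once the enone is consumed, after which the adduct has no elimination pathway.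

Step 7
Reactants: 12 methyl 6-[(R)-13-(benzyloxy)-2-(tert-butyldimethylsilyloxy)tridecyl]-2,4-dioxocyclohexane-1-carboxylate
Product: 14 5-[(R)-13-(benzyloxy)-2-(tert-butyldimethylsilyloxy)tridecyl]cyclohexane-1,3-dione, via keto acid 13 (not isolated)
Conditions: NaOH (2 M aq., 5 equiv), MeOH/THF, 60 °C; then 1 M HCl to pH 3–4, EtOAc, 50 °C
Reagents that add atoms: none
Why: Saponification followed by mild acidification gives a β-keto acid that should lose CO2 on gentle warming (classical ester hydrolysis and decarboxylation), the pH being kept near 4 and the substrate held in an organic phase so that the secondary silyl ether survives.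

Step 8
Reactants: 14 5-[(R)-13-(benzyloxy)-2-(tert-butyldimethylsilyloxy)tridecyl]cyclohexane-1,3-dione
Product: 15 5-[(R)-13-(benzyloxy)-2-(tert-butyldimethylsilyloxy)tridecyl]-3-methoxycyclohex-2-en-1-one (pair of C5 epimers)
Conditions: Me3SiCHN2 (2 M in hexanes, 1.5 equiv), MeOH/toluene, 0 °C → rt
Reagents that add atoms: trimethylsilyldiazomethane, C[Si](C)(C)C=[N+]=[N-]
Why: The dione is a vinylogous acid and should be O-methylated under neutral conditions by the diazomethane equivalent released from Me3SiCHN2 in methanol, and since its two carbonyl groups are equivalent only one constitutional enol ether can form, as two C5 epimers that converge in step 9.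

Step 9
Reactants: 15 5-[(R)-13-(benzyloxy)-2-(tert-butyldimethylsilyloxy)tridecyl]-3-methoxycyclohex-2-en-1-one
Product: 19 3-[(R)-13-(benzyloxy)-2-(tert-butyldimethylsilyloxy)tridecyl]-5-methoxyphenol, via selenide 16 (not isolated), via selenoxide 17 (not isolated), via dienone 18 (not isolated)
Conditions: LiN(iPr)2 (1.15 equiv), THF, −78 °C; PhSeBr (1.2 equiv), −78 °C; then pyridine, 30% H2O2 (excess), 0 °C → rt
Reagents that add atoms: none
Why: Kinetic α′-deprotonation of the vinylogous ester at C6, selenenylation of the enolate, and selenoxide syn-elimination toward the only β-hydrogen (C5–H) should give the cross-conjugated dienone, which is the keto tautomer of the phenol and aromatizes at once, leaving the methyl ether on C3 and the free hydroxyl on C5.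

Step 10
Reactants: 19 3-[(R)-13-(benzyloxy)-2-(tert-butyldimethylsilyloxy)tridecyl]-5-methoxyphenol
Product: 20 (R)-{[13-(benzyloxy)-1-[3-(benzyloxy)-5-methoxyphenyl]tridecan-2-yl]oxy}(tert-butyl)dimethylsilane
Conditions: BnBr (1.2 equiv), K2CO3 (2 equiv), DMF, rt
Reagents that add atoms: benzyl bromide, BrCc1ccccc1
Why: Williamson benzylation of the phenoxide under carbonate conditions masks the phenol before the secondary alcohol is exposed and does not disturb the silyl ether.

Step 11
Reactants: 20 (R)-{[13-(benzyloxy)-1-[3-(benzyloxy)-5-methoxyphenyl]tridecan-2-yl]oxy}(tert-butyl)dimethylsilane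
Product: 21 (R)-13-(benzyloxy)-1-[3-(benzyloxy)-5-methoxyphenyl]tridecan-2-ol
Conditions: Bu4NF (1.5 equiv), THF, rt
Reagents that add atoms: none
Why: Fluoride-mediated desilylation, driven by the strong Si–F bond, frees only the secondary alcohol because benzyl and methyl ethers are inert to fluoride.

Step 12
Reactants: 21 (R)-13-(benzyloxy)-1-[3-(benzyloxy)-5-methoxyphenyl]tridecan-2-ol
Product: 22 (R)-13-(benzyloxy)-1-[3-(benzyloxy)-5-methoxyphenyl]tridecan-2-yl acetate
Conditions: Ac2O (2 equiv), pyridine (3 equiv), DMAP (5 mol%), CH2Cl2, rt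
Reagents that add atoms: acetic anhydride, CC(=O)OC(C)=O
Why: DMAP-catalysed acylation of the only free hydroxyl group proceeds at oxygen without breaking the C–O bond, so the (R) configuration is retained.

Step 13
Reactants: 22 (R)-13-(benzyloxy)-1-[3-(benzyloxy)-5-methoxyphenyl]tridecan-2-yl acetate
Product: 23 (R)-13-hydroxy-1-(3-hydroxy-5-methoxyphenyl)tridecan-2-yl acetate
Conditions: H2 (1 atm), 10% Pd/C, EtOAc/EtOH, rt
Reagents that add atoms: none
Why: Heterogeneous catalytic hydrogenolysis should cleave both benzylic C–O bonds (aryl and alkyl benzyl ether) in one operation, while the homobenzylic acetate, the aryl methyl ether and the arene are inert at one atmosphere.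

Compound list

1 | dodecane-1,12-diol | OCCCCCCCCCCCCO | starting material
2 | 12-(benzyloxy)dodecan-1-ol | OCCCCCCCCCCCCOCc1ccccc1 | intermediate
3 | 12-(benzyloxy)dodecanal | O=CCCCCCCCCCCCOCc1ccccc1 | intermediate
4 | B-allyldiisopinocampheylborane of the (+)-α-pinene series (both isopinocampheyl groups as in (1R,2R,3R,5S)-isopinocampheol; 1 M solution in pentane) | C=CCB([C@@H]1C[C@@H]2C[C@@H](C2(C)C)[C@H]1C)[C@@H]1C[C@@H]2C[C@@H](C2(C)C)[C@H]1C | starting material
5 | (R)-15-(benzyloxy)pentadec-1-en-4-yl diisopinocampheylborinate | C=CC[C@@H](CCCCCCCCCCCOCc1ccccc1)OB([C@@H]1C[C@@H]2C[C@@H](C2(C)C)[C@H]1C)[C@@H]1C[C@@H]2C[C@@H](C2(C)C)[C@H]1C | intermediate (not isolated)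
6 | (R)-15-(benzyloxy)pentadec-1-en-4-ol | C=CC[C@@H](CCCCCCCCCCCOCc1ccccc1)O | intermediate
7 | (R)-tert-butyl{[15-(benzyloxy)pentadec-1-en-4-yl]oxy}dimethylsilane | C=CC[C@@H](CCCCCCCCCCCOCc1ccccc1)O[Si](C)(C)C(C)(C)C | intermediate
8 | methyl vinyl ketone (but-3-en-2-one) | C=CC(C)=O | starting material
9 | (R,E)-17-(benzyloxy)-6-(tert-butyldimethylsilyloxy)heptadec-3-en-2-one | CC(=O)/C=C/C[C@@H](CCCCCCCCCCCOCc1ccccc1)O[Si](C)(C)C(C)(C)C | intermediate
10 | dimethyl malonate | COC(=O)CC(=O)OC | starting material
11 | dimethyl 2-[(6R)-17-(benzyloxy)-6-(tert-butyldimethylsilyloxy)-2-oxoheptadecan-4-yl]malonate (both C4 epimers) | COC(=O)C(C(=O)OC)C(CC(C)=O)C[C@@H](CCCCCCCCCCCOCc1ccccc1)O[Si](C)(C)C(C)(C)C | intermediate (not isolated)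
12 | methyl 6-[(R)-13-(benzyloxy)-2-(tert-butyldimethylsilyloxy)tridecyl]-2,4-dioxocyclohexane-1-carboxylate (mixture at ring C1 and C6, partly enolised) | COC(=O)C1C(=O)CC(=O)CC1C[C@@H](CCCCCCCCCCCOCc2ccccc2)O[Si](C)(C)C(C)(C)C | intermediate
13 | 6-[(R)-13-(benzyloxy)-2-(tert-butyldimethylsilyloxy)tridecyl]-2,4-dioxocyclohexane-1-carboxylic acid | OC(=O)C1C(=O)CC(=O)CC1C[C@@H](CCCCCCCCCCCOCc2ccccc2)O[Si](C)(C)C(C)(C)C | intermediate (not isolated)
14 | 5-[(R)-13-(benzyloxy)-2-(tert-butyldimethylsilyloxy)tridecyl]cyclohexane-1,3-dione | O=C1CC(=O)CC(C[C@@H](CCCCCCCCCCCOCc2ccccc2)O[Si](C)(C)C(C)(C)C)C1 | intermediate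
15 | 5-[(R)-13-(benzyloxy)-2-(tert-butyldimethylsilyloxy)tridecyl]-3-methoxycyclohex-2-en-1-one (pair of C5 epimers) | COC1=CC(=O)CC(C[C@@H](CCCCCCCCCCCOCc2ccccc2)O[Si](C)(C)C(C)(C)C)C1 | intermediate
16 | 5-[(R)-13-(benzyloxy)-2-(tert-butyldimethylsilyloxy)tridecyl]-3-methoxy-6-(phenylselanyl)cyclohex-2-en-1-one | COC1=CC(=O)C([Se]c2ccccc2)C(C[C@@H](CCCCCCCCCCCOCc2ccccc2)O[Si](C)(C)C(C)(C)C)C1 | intermediate (not isolated)
17 | 5-[(R)-13-(benzyloxy)-2-(tert-butyldimethylsilyloxy)tridecyl]-3-methoxy-6-(phenylseleninyl)cyclohex-2-en-1-one | COC1=CC(=O)C([Se](=O)c2ccccc2)C(C[C@@H](CCCCCCCCCCCOCc2ccccc2)O[Si](C)(C)C(C)(C)C)C1 | intermediate (not isolated)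
18 | 5-[(R)-13-(benzyloxy)-2-(tert-butyldimethylsilyloxy)tridecyl]-3-methoxycyclohexa-2,5-dien-1-one | COC1=CC(=O)C=C(C[C@@H](CCCCCCCCCCCOCc2ccccc2)O[Si](C)(C)C(C)(C)C)C1 | intermediate (not isolated)
19 | 3-[(R)-13-(benzyloxy)-2-(tert-butyldimethylsilyloxy)tridecyl]-5-methoxyphenol | COc1cc(O)cc(C[C@@H](CCCCCCCCCCCOCc2ccccc2)O[Si](C)(C)C(C)(C)C)c1 | intermediate
20 | (R)-{[13-(benzyloxy)-1-[3-(benzyloxy)-5-methoxyphenyl]tridecan-2-yl]oxy}(tert-butyl)dimethylsilane | COc1cc(OCc2ccccc2)cc(C[C@@H](CCCCCCCCCCCOCc2ccccc2)O[Si](C)(C)C(C)(C)C)c1 | intermediate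
21 | (R)-13-(benzyloxy)-1-[3-(benzyloxy)-5-methoxyphenyl]tridecan-2-ol | COc1cc(OCc2ccccc2)cc(C[C@@H](CCCCCCCCCCCOCc2ccccc2)O)c1 | intermediate
22 | (R)-13-(benzyloxy)-1-[3-(benzyloxy)-5-methoxyphenyl]tridecan-2-yl acetate | COc1cc(OCc2ccccc2)cc(C[C@@H](CCCCCCCCCCCOCc2ccccc2)OC(C)=O)c1 | intermediate
23 | (R)-13-hydroxy-1-(3-hydroxy-5-methoxyphenyl)tridecan-2-yl acetate (CNP0164512.1) | COc1cc(O)cc(C[C@@H](CCCCCCCCCCCO)OC(C)=O)c1 | target

Total step count: 13. Longest linear sequence: 13 steps (1 → 23).

Steps most likely to fail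

Step 6 (key annulation). What may go wrong: γ-deprotonation of the enone followed by vinylogous β-elimination of the silanolate outruns conjugate addition, or the Claisen closure stalls at the open-chain adduct and retro-Michael cleavage sets in on heating. The fallback uses known chemistry and attaches the side chain to a ready-made arene instead of building the ring. It sets out from aldehyde 3, which Corey–Chaykovsky methylenation (Me3SI, NaH, DMSO/THF) converts into racemic 2-[11-(benzyloxy)undecyl]oxirane F1. Jacobsen hydrolytic kinetic resolution of F1 with 0.55 equiv of water and the enantiomer of (salen)Co(OAc) (trivalent cobalt) that leaves the (R)-epoxide, expected to be the (R,R) complex, should give (R)-2-[11-(benzyloxy)undecyl]oxirane F2. Commercial 3-bromo-5-methoxyphenol F3 is benzylated (BnBr, K2CO3, DMF) to 1-(benzyloxy)-3-bromo-5-methoxybenzene F4, which with Mg in THF gives [3-(benzyloxy)-5-methoxyphenyl]magnesium bromide F5. F5 should open F2 at the unsubstituted carbon under CuI catalysis (10 mol%, THF, −30 °C), with the carbinol carbon untouched, and deliver alcohol 21, where the fallback comes back to the route before step 12.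

Step 9 (aromatization). What may go wrong: enolization toward C4 instead of C6, double selenenylation, or electrophilic attack of selenium species on the electron-rich phenol during the oxidation. The fallback is a Saegusa–Ito oxidation. It sets out from enol ether 15, which with LiN(iPr)2 and then Me3SiCl in THF at −78 °C should give the silyl dienol ether 5-[(R)-13-(benzyloxy)-2-(tert-butyldimethylsilyloxy)tridecyl]-1-methoxy-3-(trimethylsilyloxy)cyclohexa-1,3-diene F6. Pd(OAc)2 (divalent palladium, 1.05 equiv) in MeCN at rt should then dehydrosilylate F6 to dienone 18, which tautomerises to phenol 19, where the fallback comes back to the route before step 10.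

Step 7 (hydrolysis and decarboxylation). What may go wrong: loss of the silyl ether during acidification and warming, or incomplete saponification of the enolised, hindered keto ester. The fallback removes the ester under neutral conditions as an allyl ester. It sets out from enone 9, which is annulated with diallyl malonate F7 (NaH, THF, 0 °C then 60 °C) through the diallyl Michael adduct, diallyl 2-[(6R)-17-(benzyloxy)-6-(tert-butyldimethylsilyloxy)-2-oxoheptadecan-4-yl]malonate F8, to allyl 6-[(R)-13-(benzyloxy)-2-(tert-butyldimethylsilyloxy)tridecyl]-2,4-dioxocyclohexane-1-carboxylate F9. Pd(OAc)2 (5 mol%), PPh3, HCO2H and Et3N in THF at rt (Tsuji deallylation with formate as the hydride source, through zerovalent palladium formed in the flask) should then remove the allyl group and the carboxyl carbon and give dione 14, where the fallback comes back to the route before step 8.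

Further compounds

F1 | step 6 | racemic 2-[11-(benzyloxy)undecyl]oxirane | C1OC1CCCCCCCCCCCOCc1ccccc1
F2 | step 6 | (R)-2-[11-(benzyloxy)undecyl]oxirane | c1ccccc1COCCCCCCCCCCC[C@@H]1CO1
F3 | step 6 | 3-bromo-5-methoxyphenol (purchased) | COc1cc(O)cc(Br)c1
F4 | step 6 | 1-(benzyloxy)-3-bromo-5-methoxybenzene | COc1cc(Br)cc(OCc2ccccc2)c1
F5 | step 6 | [3-(benzyloxy)-5-methoxyphenyl]magnesium bromide | COc1cc([Mg]Br)cc(OCc2ccccc2)c1
F6 | step 9 | 5-[(R)-13-(benzyloxy)-2-(tert-butyldimethylsilyloxy)tridecyl]-1-methoxy-3-(trimethylsilyloxy)cyclohexa-1,3-diene | COC1=CC(O[Si](C)(C)C)=CC(C[C@@H](CCCCCCCCCCCOCc2ccccc2)O[Si](C)(C)C(C)(C)C)C1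
F7 | step 7 | diallyl malonate (purchased) | C=CCOC(=O)CC(=O)OCC=C
F8 | step 7 | diallyl 2-[(6R)-17-(benzyloxy)-6-(tert-butyldimethylsilyloxy)-2-oxoheptadecan-4-yl]malonate | C=CCOC(=O)C(C(=O)OCC=C)C(CC(C)=O)C[C@@H](CCCCCCCCCCCOCc1ccccc1)O[Si](C)(C)C(C)(C)C
F9 | step 7 | allyl 6-[(R)-13-(benzyloxy)-2-(tert-butyldimethylsilyloxy)tridecyl]-2,4-dioxocyclohexane-1-carboxylate | C=CCOC(=O)C1C(=O)CC(=O)CC1C[C@@H](CCCCCCCCCCCOCc2ccccc2)O[Si](C)(C)C(C)(C)C
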